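## Retrosynthetic overview

Eudesmane numbering is used throughout: C1 = CHBr, C4 = C(OH)CH3, C5/C10 = ring fusion, C6 = CHOAc, C7 = CH‑iPr.

1. Target ⇒ acetylation of the C6 alcohol; the C4 carbinol comes from equatorial CH3 addition to a 15‑nor‑4‑ketone.
2. Ring B (formed second) ⇒ intramolecular carbonyl‑ene reaction (C6–C7 bond) of a ring A aldehyde carrying a 4‑methylpent‑3‑enyl chain on C10; this sets C6 and C7.
3. Ring A (formed first) ⇒ proposed catalytic enantioselective 6‑endo bromocarbocyclization of an acyclic (E)‑alkenyl β‑keto ester (C5–C10 bond; sets C1–Br and C10).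
4. β‑Keto ester ⇒ methyl acetoacetate dianion + an (E)‑allylic bromide made from hex‑1‑en‑5‑yne; the vinyl group is inert to Br+ and is turned into the prenyl‑type alkene by cross‑metathesis after the bromocyclization.

Assumption: the enantiomer of the titanium TADDOLate (TADDOLate = 2,2‑dimethyl‑α,α,α',α'‑tetra(1‑naphthyl)‑1,3‑dioxolane‑4,5‑dimethanolate) that gives the (1R,2R,3R) cyclization product is used in step 4; hex‑1‑en‑5‑yne is taken as a catalogue chemical.

## Route

Step 1
Reactants: 1 hex-1-en-5-yne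
Product: 3 (2E)-3-methylhepta-2,6-dien-1-ol, via alkenylalane 2 (not isolated)
Conditions: Me3Al (2 equiv), Cp2ZrCl2 (0.2 equiv), CH2Cl2, 0 → 23 °C; then (CH2O)n, 0 → 23 °C; aq. HCl
Reagents that add atoms: trimethylaluminium, C[Al](C)C; formaldehyde (as paraformaldehyde), C=O
Why: Zirconium-catalysed Negishi carboalumination adds CH3–Al syn across the alkyne only (the monosubstituted alkene is inert), and the (E)-alkenylalane is hydroxymethylated with retention, fixing the (E)-trisubstituted alkene.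

Step 2
Reactants: 3 (2E)-3-methylhepta-2,6-dien-1-ol
Product: 4 (2E)-1-bromo-3-methylhepta-2,6-diene
Conditions: PBr3 (0.4 equiv), Et2O, −10 → 0 °C
Reagents that add atoms: phosphorus tribromide, BrP(Br)Br
Why: Standard conversion of a primary allylic alcohol to the allylic bromide (as for geranyl bromide), with retention of the alkene geometry.

Step 3
Reactants: 4 (2E)-1-bromo-3-methylhepta-2,6-diene; 5 methyl acetoacetate
Product: 7 methyl (6E)-7-methyl-3-oxoundeca-6,10-dienoate, via acetoacetate dianion 6 (not isolated)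
Conditions: NaH (1.1 equiv), THF, 0 °C; n-BuLi (1.05 equiv), 0 °C; then 4, 0 → 23 °C; aq. HCl
Reagents that add atoms: none
Why: Weiler dianion alkylation: the γ-carbon of the acetoacetate dianion displaces the allylic bromide, giving the β-keto ester with the (E)-alkene untouched.

Step 4
Reactants: 7 methyl (6E)-7-methyl-3-oxoundeca-6,10-dienoate
Product: 9 methyl (1R,2R,3R)-3-bromo-2-(but-3-en-1-yl)-2-methyl-6-oxocyclohexane-1-carboxylate, via alpha-bromo keto ester 8 (not isolated)
Conditions: NBS (1.05 equiv), TiCl2[1-Np-TADDOLate] (10 mol %, enantiomer as required for (1R,2R,3R)-9), 4 Å MS, CH2Cl2–MeNO2 (3:1), −40 °C; then −20 → 0 °C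
Reagents that add atoms: N-bromosuccinimide, O=C1CCC(=O)N1Br
Why: Proposed new method: a chiral tetravalent titanium enolate-controlled 6-endo bromocarbocyclization in which NBS first α-brominates the TADDOLate-bound enolate to 8, whose Lewis-acid-activated C–Br bond hands Br+ back reversibly to the only nucleophilic (trisubstituted) alkene, and the bromiranium ion is then opened at its tertiary carbon, anti to Br, by the enolate carbon through a chair transition state (the (E)-alkene places CH3 axial and the butenyl chain and Br equatorial, Br cis to CH3) while the ligand-shielded enolate face accepts only one bromiranium enantiomer (the mismatched ion pair reverts by Br+ transfer), so ring A, the C5–C10 bond and the absolute configuration at C1 and C10 are set in one step and the ester at C5 settles equatorial; the closest known reaction types are the titanium TADDOLate-mediated enantioselective iodocarbocyclization of alkenyl malonates (5-exo), chiral Lewis acid α-halogenation of β-keto esters and racemic bromonium-initiated cation–olefin cyclizations ended by β-keto esters.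

Step 5
Reactants: 9 methyl (1R,2R,3R)-3-bromo-2-(but-3-en-1-yl)-2-methyl-6-oxocyclohexane-1-carboxylate
Product: 10 methyl (6R,7R,8R)-8-bromo-7-(but-3-en-1-yl)-7-methyl-1,4-dioxaspiro[4.5]decane-6-carboxylate
Conditions: HOCH2CH2OH (5 equiv), TsOH·H2O (5 mol %), benzene, reflux, Dean–Stark
Reagents that add atoms: ethane-1,2-diol, OCCO
Why: Acid-catalysed ketalization of the β-keto ester ketone masks C4 for the reduction and ene steps; the bromide, ester and alkene are inert and no stereocentre is touched.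

Step 6
Reactants: 10 methyl (6R,7R,8R)-8-bromo-7-(but-3-en-1-yl)-7-methyl-1,4-dioxaspiro[4.5]decane-6-carboxylate
Product: 11 [(6S,7R,8R)-8-bromo-7-(but-3-en-1-yl)-7-methyl-1,4-dioxaspiro[4.5]decan-6-yl]methanol
Conditions: iBu2AlH (2.5 equiv), CH2Cl2, −78 → 0 °C; aq. KNaC4H4O6
Reagents that add atoms: none
Why: Ester-to-primary-alcohol reduction with iBu2AlH, which does not reduce the secondary alkyl bromide or the ketal (the descriptor at C6 changes only through ligand priorities).

Step 7
Reactants: 11 [(6S,7R,8R)-8-bromo-7-(but-3-en-1-yl)-7-methyl-1,4-dioxaspiro[4.5]decan-6-yl]methanol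
Product: 12 [(6S,7R,8R)-8-bromo-7-methyl-7-(4-methylpent-3-en-1-yl)-1,4-dioxaspiro[4.5]decan-6-yl]methanol
Conditions: 2-methylbut-2-ene (excess), second-generation Grubbs catalyst RuCl2(H2IMes)(PCy3)(=CHPh) (5 mol %), CH2Cl2, 40 °C
Reagents that add atoms: 2-methylbut-2-ene, CC=C(C)C
Why: Olefin cross-metathesis of a terminal alkene with 2-methylbut-2-ene is a standard way to install the isopropylidene (prenyl-type) terminus, and it tolerates the free alcohol and the bromide.

Step 8
Reactants: 12 [(6S,7R,8R)-8-bromo-7-methyl-7-(4-methylpent-3-en-1-yl)-1,4-dioxaspiro[4.5]decan-6-yl]methanol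
Product: 13 (6S,7R,8R)-8-bromo-7-methyl-7-(4-methylpent-3-en-1-yl)-1,4-dioxaspiro[4.5]decane-6-carbaldehyde
Conditions: Dess–Martin periodinane (1.3 equiv), pyridine, CH2Cl2, 0 → 23 °C
Reagents that add atoms: none
Why: Dess–Martin oxidation gives the aldehyde under buffered, non-epimerizing conditions that leave the ketal, alkene and bromide intact.

Step 9
Reactants: 13 (6S,7R,8R)-8-bromo-7-methyl-7-(4-methylpent-3-en-1-yl)-1,4-dioxaspiro[4.5]decane-6-carbaldehyde
Product: 14 (4'R,4a'R,7'S,8'S,8a'S)-4'-bromo-4a'-methyl-7'-(prop-1-en-2-yl)octahydro-2'H-spiro[[1,3]dioxolane-2,1'-naphthalen]-8'-ol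
Conditions: ZnBr2 (1.2 equiv), CH2Cl2, 0 °C
Reagents that add atoms: none
Why: Intramolecular carbonyl-ene reaction of the citronellal-to-isopulegol type: the aldehyde, chelated by ZnBr2 to the equatorial dioxolane oxygen, closes ring B through a trans-decalin chair transition state with the C6–O bond and the C7 substituent both equatorial, which sets 6α-OH and 7β-isopropenyl (trans to each other, H6 anti to H5).

Step 10
Reactants: 14 (4'R,4a'R,7'S,8'S,8a'S)-4'-bromo-4a'-methyl-7'-(prop-1-en-2-yl)octahydro-2'H-spiro[[1,3]dioxolane-2,1'-naphthalen]-8'-ol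
Product: 15 (4'R,4a'R,7'S,8'S,8a'S)-4'-bromo-4a'-methyl-7'-(propan-2-yl)octahydro-2'H-spiro[[1,3]dioxolane-2,1'-naphthalen]-8'-ol
Conditions: H2 (3 atm), RhCl(PPh3)3 (5 mol %), benzene–EtOH (1:1), 23 °C
Reagents that add atoms: none
Why: Homogeneous hydrogenation of the 1,1-disubstituted alkene to isopropyl; RhCl(PPh3)3 does not cleave the secondary C–Br bond and no stereocentre is created.

Step 11
Reactants: 15 (4'R,4a'R,7'S,8'S,8a'S)-4'-bromo-4a'-methyl-7'-(propan-2-yl)octahydro-2'H-spiro[[1,3]dioxolane-2,1'-naphthalen]-8'-ol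
Product: 16 (4R,4aR,7S,8S,8aS)-4-bromo-8-hydroxy-4a-methyl-7-(propan-2-yl)octahydronaphthalen-1(2H)-one
Conditions: 1 M aq. HCl, THF, 23 °C
Reagents that add atoms: water, O
Why: Mild acetal hydrolysis releases the C4 ketone; the trans ring fusion at C5 is kept under these non-basic conditions.

Step 12
Reactants: 16 (4R,4aR,7S,8S,8aS)-4-bromo-8-hydroxy-4a-methyl-7-(propan-2-yl)octahydronaphthalen-1(2H)-one
Product: 17 (1S,2S,4aR,5R,8S,8aS)-5-bromo-4a,8-dimethyl-2-(propan-2-yl)decahydronaphthalene-1,8-diol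
Conditions: MeMgBr (3 equiv), THF, −78 → 0 °C; then H2O
Reagents that add atoms: methylmagnesium bromide, C[Mg]Br
Why: Grignard 1,2-addition in which axial (β) approach to C4 is blocked by the syn-axial C10 methyl, so CH3 enters equatorially from the α face (also the face of the C6 magnesium alkoxide), giving the axial 4β-OH and equatorial 4α-CH3 of the target.

Step 13
Reactants: 17 (1S,2S,4aR,5R,8S,8aS)-5-bromo-4a,8-dimethyl-2-(propan-2-yl)decahydronaphthalene-1,8-diol
Product: 18 (1S,2S,4aR,5R,8S,8aS)-5-bromo-8-hydroxy-4a,8-dimethyl-2-(propan-2-yl)decahydronaphthalen-1-yl acetate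
Conditions: Ac2O (3 equiv), pyridine, DMAP (10 mol %), CH2Cl2, 23 °C
Reagents that add atoms: acetic anhydride, CC(=O)OC(C)=O
Why: DMAP-catalysed acylation acetylates the secondary equatorial C6 alcohol, while the hindered tertiary axial C4 alcohol does not react under these conditions.

## Compound list

1 | hex-1-en-5-yne | C=CCCC#C | starting material
2 | (1E)-dimethyl(2-methylhexa-1,5-dien-1-yl)alane | C=CCC/C(C)=C/[Al](C)C | intermediate
3 | (2E)-3-methylhepta-2,6-dien-1-ol | C=CCC/C(C)=C/CO | intermediate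
4 | (2E)-1-bromo-3-methylhepta-2,6-diene | C=CCC/C(C)=C/CBr | intermediate
5 | methyl acetoacetate (methyl 3-oxobutanoate) | COC(=O)CC(C)=O | starting material
6 | methyl acetoacetate dianion, lithium sodium salt | [Na+].[Li+].C=C([O-])C=C([O-])OC | intermediate
7 | methyl (6E)-7-methyl-3-oxoundeca-6,10-dienoate | COC(=O)CC(=O)CC/C=C(\C)CCC=C | intermediate
8 | methyl (6E)-2-bromo-7-methyl-3-oxoundeca-6,10-dienoate (C2 not defined) | COC(=O)C(Br)C(=O)CC/C=C(\C)CCC=C | intermediate
9 | methyl (1R,2R,3R)-3-bromo-2-(but-3-en-1-yl)-2-methyl-6-oxocyclohexane-1-carboxylate (CO2Me, CH3 and Br on one face; butenyl on the other) | COC(=O)[C@H]1C(=O)CC[C@@H](Br)[C@]1(C)CCC=C | intermediate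
10 | methyl (6R,7R,8R)-8-bromo-7-(but-3-en-1-yl)-7-methyl-1,4-dioxaspiro[4.5]decane-6-carboxylate | COC(=O)[C@H]1C2(OCCO2)CC[C@@H](Br)[C@]1(C)CCC=C | intermediate
11 | [(6S,7R,8R)-8-bromo-7-(but-3-en-1-yl)-7-methyl-1,4-dioxaspiro[4.5]decan-6-yl]methanol | OC[C@H]1C2(OCCO2)CC[C@@H](Br)[C@]1(C)CCC=C | intermediate
12 | [(6S,7R,8R)-8-bromo-7-methyl-7-(4-methylpent-3-en-1-yl)-1,4-dioxaspiro[4.5]decan-6-yl]methanol | OC[C@H]1C2(OCCO2)CC[C@@H](Br)[C@]1(C)CCC=C(C)C | intermediate
13 | (6S,7R,8R)-8-bromo-7-methyl-7-(4-methylpent-3-en-1-yl)-1,4-dioxaspiro[4.5]decane-6-carbaldehyde | O=C[C@H]1C2(OCCO2)CC[C@@H](Br)[C@]1(C)CCC=C(C)C | intermediate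
14 | (4'R,4a'R,7'S,8'S,8a'S)-4'-bromo-4a'-methyl-7'-(prop-1-en-2-yl)octahydro-2'H-spiro[[1,3]dioxolane-2,1'-naphthalen]-8'-ol (trans-decalin; 1β-Br, 5α-H, 6α-OH, 7β-isopropenyl, 10β-CH3, C4 ketal) | O[C@@H]1[C@@H]2[C@@](C)(CC[C@H]1C(C)=C)[C@H](Br)CCC23OCCO3 | intermediate
15 | (4'R,4a'R,7'S,8'S,8a'S)-4'-bromo-4a'-methyl-7'-(propan-2-yl)octahydro-2'H-spiro[[1,3]dioxolane-2,1'-naphthalen]-8'-ol | O[C@@H]1[C@@H]2[C@@](C)(CC[C@H]1C(C)C)[C@H](Br)CCC23OCCO3 | intermediate
16 | (4R,4aR,7S,8S,8aS)-4-bromo-8-hydroxy-4a-methyl-7-(propan-2-yl)octahydronaphthalen-1(2H)-one | O[C@@H]1[C@@H]2[C@@](C)(CC[C@H]1C(C)C)[C@H](Br)CCC2=O | intermediate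
17 | (1S,2S,4aR,5R,8S,8aS)-5-bromo-4a,8-dimethyl-2-(propan-2-yl)decahydronaphthalene-1,8-diol (1β-bromoeudesmane-4β,6α-diol) | O[C@@H]1[C@@H]2[C@@](C)(CC[C@H]1C(C)C)[C@H](Br)CC[C@]2(C)O | intermediate
18 | (1S,2S,4aR,5R,8S,8aS)-5-bromo-8-hydroxy-4a,8-dimethyl-2-(propan-2-yl)decahydronaphthalen-1-yl acetate (CNP0136555.3) | CC(=O)O[C@@H]1[C@@H]2[C@@](C)(CC[C@H]1C(C)C)[C@H](Br)CC[C@]2(C)O | target

## Step count and risk

Total step count: 13. Longest linear sequence: 13 steps (from hex-1-en-5-yne, compound 1).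

Steps most likely to fail:

1. Step 4 (the proposed bromocarbocyclization). Likely failure modes are O-cyclization to a cyclic enol ether, α,α-dibromination, or low enantioselectivity. The fallback uses known chemistry, sets out from bromide 4 and comes back at alcohol 11. Commercial (−)-menthyl acetoacetate F1 is converted to its dianion (NaH, n-BuLi, THF) and alkylated with 4 to give menthyl keto ester F2. A racemic bromonium-induced cation–olefin cyclization with Et2SBr·SbCl5Br (MeNO2, −25 °C) then gives two diastereomeric menthyl esters, from which the (1R,2R,3R) ring diastereomer, menthyl bromo keto ester F3, is separated by chromatography or crystallization. Ketalization (ethane-1,2-diol, TsOH·H2O) gives menthyl ketal ester F4, and reduction with iBu2AlH removes the auxiliary as (−)-menthol and delivers 11.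

2. Step 9 (carbonyl-ene closure of ring B). Risks are Lewis acid opening of the ketal, Prins-type by-products, or the C6 epimer. The fallback sets out from alcohol 11 (before the cross-metathesis) and comes back at 15. Dess–Martin oxidation gives butenyl aldehyde F5; chelation-controlled addition of (3-methylbut-1-en-2-yl)magnesium bromide from the open α face gives allylic alcohol F6. Ring-closing metathesis with the second-generation Hoveyda–Grubbs catalyst RuCl2(H2IMes)(=CH-2-iPrO-C6H4) closes ring B as cyclohexenol F7. Hydroxyl-directed hydrogenation with [Ir(cod)(PCy3)(py)]PF6 then adds H2 syn to the C6 hydroxyl and gives 15.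

3. Step 12 (methyl addition to the β-hydroxy ketone). Risks are enolization, retro-aldol opening of ring B, or a C4 epimer mixture. The fallback sets out from ketone 16 and comes back at diol 17. Corey–Chaykovsky methylenation with dimethylsulfoxonium methylide (Me3S(O)I, NaH, DMSO) transfers CH2 equatorially and gives spiro-epoxide F8 with the oxygen axial (β). LiAlH4 (THF, 0 °C) opens the oxirane at its CH2 terminus to give 17; the secondary bromide next to the quaternary carbon is expected to survive these conditions.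

Further compounds
F1 | step 4 | (1R,2S,5R)-5-methyl-2-(propan-2-yl)cyclohexyl 3-oxobutanoate ((−)-menthyl acetoacetate) | C[C@@H]1CC[C@H]([C@@H](C1)OC(=O)CC(C)=O)C(C)C
F2 | step 4 | (1R,2S,5R)-5-methyl-2-(propan-2-yl)cyclohexyl (6E)-7-methyl-3-oxoundeca-6,10-dienoate | C[C@@H]1CC[C@H]([C@@H](C1)OC(=O)CC(=O)CC/C=C(\C)CCC=C)C(C)C
F3 | step 4 | (1R,2S,5R)-5-methyl-2-(propan-2-yl)cyclohexyl (1R,2R,3R)-3-bromo-2-(but-3-en-1-yl)-2-methyl-6-oxocyclohexane-1-carboxylate | C[C@@H]1CC[C@H]([C@@H](C1)OC(=O)[C@H]2C(=O)CC[C@@H](Br)[C@]2(C)CCC=C)C(C)C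
F4 | step 4 | (1R,2S,5R)-5-methyl-2-(propan-2-yl)cyclohexyl (6R,7R,8R)-8-bromo-7-(but-3-en-1-yl)-7-methyl-1,4-dioxaspiro[4.5]decane-6-carboxylate | C[C@@H]1CC[C@H]([C@@H](C1)OC(=O)[C@H]2C3(OCCO3)CC[C@@H](Br)[C@]2(C)CCC=C)C(C)C
F5 | step 9 | (6S,7R,8R)-8-bromo-7-(but-3-en-1-yl)-7-methyl-1,4-dioxaspiro[4.5]decane-6-carbaldehyde | O=C[C@H]1C2(OCCO2)CC[C@@H](Br)[C@]1(C)CCC=C
F6 | step 9 | (1R)-1-[(6S,7R,8R)-8-bromo-7-(but-3-en-1-yl)-7-methyl-1,4-dioxaspiro[4.5]decan-6-yl]-3-methyl-2-methylidenebutan-1-ol | O[C@@H](C(=C)C(C)C)[C@H]1C2(OCCO2)CC[C@@H](Br)[C@]1(C)CCC=C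
F7 | step 9 | (4'R,4a'R,8'R,8a'S)-4'-bromo-4a'-methyl-7'-(propan-2-yl)-3',4',4a',5',8',8a'-hexahydro-2'H-spiro[[1,3]dioxolane-2,1'-naphthalen]-8'-ol | O[C@@H]1[C@@H]2[C@@](C)(CC=C1C(C)C)[C@H](Br)CCC23OCCO3
F8 | step 12 | (1S,4R,4aR,7S,8S,8aS)-4-bromo-4a-methyl-7-(propan-2-yl)octahydro-2H-spiro[naphthalene-1,2'-oxiran]-8-ol | O[C@@H]1[C@@H]2[C@@](C)(CC[C@H]1C(C)C)[C@H](Br)CC[C@]23OC3
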